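The β‑aryl ketone and the β‑hydroxy ketone of the target share one α‑carbon, so a conjugate arylation followed by an intramolecular aldol addition can build the bicycle in one step.

Numbered as the bicyclo[3.2.1]octan-8-one, the methoxy bridgehead C1 is the α-carbon of the C8 ketone and carries both the aryl-bearing C7 and the carbinol C2: a β-aryl ketone and a β-hydroxy ketone share one donor carbon. Cutting C7–aryl (conjugate addition) and C1–C2 (aldol) opens the six-membered ring C1–C2–C3–C4–C5–C8 and leaves the five-membered ring C1–C7–C6–C5–C8 as a 2-methoxycyclopent-2-enone whose quaternary carbon bears the allyl group and an (R)-2-methoxy-3-oxopropyl arm. One rhodium-catalysed step joins this enone aldehyde to (3,4,5-trimethoxyphenyl)boronic acid, closes the bridged ring and sets C7, C1 and C2. Two purchased stereocentres (C6, C3) relay all others.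

Key step: step 10

Remark on numbering: C1–C8 in the overview and in step 10 are the locants of the target (C1 methoxy bridgehead, C2 CHOH, C3 CHOMe, C4 CH2, C5 allyl bridgehead, C6 CHMe, C7 CH‑aryl, C8 C=O); intermediates carry the locants of their own names.
Assumption: methyl (2S)-2,3-dihydroxypropanoate (1) and (4R)-4-methyloxolan-2-one (5) are bought as single enantiomers.

**Step 1**
Reactants: 1 methyl (2S)-2,3-dihydroxypropanoate
Product: 2 methyl (2S)-3-{[tert-butyl(diphenyl)silyl]oxy}-2-hydroxypropanoate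
Conditions: TBDPSCl, imidazole, DMF, 0 °C
Reagents that add atoms: tert-butyl(chloro)diphenylsilane, CC(C)(C)[Si](Cl)(c1ccccc1)c1ccccc1
Why: Silylation of an alcohol, in which the bulky chlorosilane should take the primary hydroxyl and leave the purchased stereocentre untouched.

**Step 2**
Reactants: 2 methyl (2S)-3-{[tert-butyl(diphenyl)silyl]oxy}-2-hydroxypropanoate
Product: 3 methyl (2S)-3-{[tert-butyl(diphenyl)silyl]oxy}-2-methoxypropanoate
Conditions: MeI, Ag2O, 4 Å MS, Et2O, rt, dark
Reagents that add atoms: iodomethane, CI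
Why: Purdie methylation (silver oxide-mediated Williamson etherification) of an α-hydroxy ester avoids an ester enolate, so the centre that becomes C3 of the target should keep its configuration.

**Step 3**
Reactants: 3 methyl (2S)-3-{[tert-butyl(diphenyl)silyl]oxy}-2-methoxypropanoate
Product: 4 (2R)-3-{[tert-butyl(diphenyl)silyl]oxy}-2-methoxypropan-1-ol
Conditions: LiBH4, THF, 0 °C → rt
Reagents that add atoms: none
Why: Borohydride reduction of the ester to the primary alcohol changes no bond at the stereocentre (the descriptor becomes R by priority only), and the TBDPS group is chosen to resist the 1,3-silyl shift that would racemise this compound.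

**Step 4**
Reactants: 4 (2R)-3-{[tert-butyl(diphenyl)silyl]oxy}-2-methoxypropan-1-ol; 5 (4R)-4-methyloxolan-2-one
Product: 8 (3R,4R)-3-[(2R)-3-{[tert-butyl(diphenyl)silyl]oxy}-2-methoxypropyl]-4-methyloxolan-2-one, via triflate 6 (not isolated), via lithium enolate 7 (not isolated)
Conditions: 4, Tf2O, 2,6-lutidine, CH2Cl2, −78 °C; 5, LDA, THF, −78 °C; then 6, −78 → −30 °C
Reagents that add atoms: trifluoromethanesulfonic anhydride, O=S(=O)(OS(=O)(=O)C(F)(F)F)C(F)(F)F (its triflyl group is carried by intermediate 6 only)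
Why: SN2 alkylation of a lithium lactone enolate by a primary triflate, the leaving group needed at a β-branched β-alkoxy carbon; attack trans to the ring methyl is expected but immaterial, because this centre is planarised again in step 5.

**Step 5**
Reactants: 8 (3R,4R)-3-[(2R)-3-{[tert-butyl(diphenyl)silyl]oxy}-2-methoxypropyl]-4-methyloxolan-2-one
Product: 10 (3S,4R)-3-[(2R)-3-{[tert-butyl(diphenyl)silyl]oxy}-2-methoxypropyl]-4-methyl-3-(prop-2-en-1-yl)oxolan-2-one, via lithium enolate 9 (not isolated)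
Conditions: LDA, THF, −78 °C; allyl bromide, DMPU, −78 → −20 °C
Reagents that add atoms: 3-bromoprop-1-ene (allyl bromide), C=CCBr
Why: Enolate alkylation forms the quaternary centre, with allyl bromide expected on the enolate face anti to the neighbouring C4 methyl (1,2-induction in the five-membered ring), which leaves the methoxypropyl arm cis to that methyl.

**Step 6**
Reactants: 10 (3S,4R)-3-[(2R)-3-{[tert-butyl(diphenyl)silyl]oxy}-2-methoxypropyl]-4-methyl-3-(prop-2-en-1-yl)oxolan-2-one; 11 diethyl (methoxymethyl)phosphonate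
Product: 13 diethyl [(3S)-3-[(2R)-3-{[tert-butyl(diphenyl)silyl]oxy}-2-methoxypropyl]-3-[(2R)-1-hydroxypropan-2-yl]-1-methoxy-2-oxohex-5-en-1-yl]phosphonate (C1 epimers; in equilibrium with its cyclic hemiketal), via lithiated phosphonate 12 (not isolated)
Conditions: 11 (3 equiv), LDA, THF, −78 °C; then 10, −78 → 0 °C; aq. NH4Cl
Reagents that add atoms: none
Why: Acylation of an α-lithiated phosphonate by the lactone carbonyl (β-ketophosphonate synthesis) should work because 10 has no enolisable α-hydrogen, ring opening frees the primary alcohol, and excess anion stores the product as its phosphonate enolate.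

**Step 7**
Reactants: 13 diethyl [(3S)-3-[(2R)-3-{[tert-butyl(diphenyl)silyl]oxy}-2-methoxypropyl]-3-[(2R)-1-hydroxypropan-2-yl]-1-methoxy-2-oxohex-5-en-1-yl]phosphonate
Product: 15 (4S,5S)-5-[(2R)-3-{[tert-butyl(diphenyl)silyl]oxy}-2-methoxypropyl]-2-methoxy-4-methyl-5-(prop-2-en-1-yl)cyclopent-2-en-1-one, via aldehyde 14 (not isolated)
Conditions: DMP, CH2Cl2, 0 °C → rt; then LiCl, iPr2NEt, MeCN, rt
Reagents that add atoms: none
Why: Dess–Martin oxidation followed by intramolecular Horner–Wadsworth–Emmons olefination under Masamune–Roush conditions (lactone-to-cyclopentenone annulation) closes the 2-methoxy enone, the weak amine base being chosen to spare the α-methyl aldehyde centre.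

**Step 8**
Reactants: 15 (4S,5S)-5-[(2R)-3-{[tert-butyl(diphenyl)silyl]oxy}-2-methoxypropyl]-2-methoxy-4-methyl-5-(prop-2-en-1-yl)cyclopent-2-en-1-one
Product: 16 (4S,5S)-5-[(2R)-3-hydroxy-2-methoxypropyl]-2-methoxy-4-methyl-5-(prop-2-en-1-yl)cyclopent-2-en-1-one
Conditions: TBAF, AcOH, THF, 0 °C → rt
Reagents that add atoms: none
Why: Fluoride cleavage of the silyl ether, buffered with acetic acid so that the enone and its γ-stereocentre see no strong base.

**Step 9**
Reactants: 16 (4S,5S)-5-[(2R)-3-hydroxy-2-methoxypropyl]-2-methoxy-4-methyl-5-(prop-2-en-1-yl)cyclopent-2-en-1-one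
Product: 17 (2R)-2-methoxy-3-[(1S,5S)-3-methoxy-5-methyl-2-oxo-1-(prop-2-en-1-yl)cyclopent-3-en-1-yl]propanal
Conditions: DMP, CH2Cl2, 0 °C; used at once
Reagents that add atoms: none
Why: Dess–Martin oxidation of the primary alcohol under near-neutral conditions, under which an α-alkoxy aldehyde should keep its configuration.

**Step 10**
Reactants: 17 (2R)-2-methoxy-3-[(1S,5S)-3-methoxy-5-methyl-2-oxo-1-(prop-2-en-1-yl)cyclopent-3-en-1-yl]propanal; 18 (3,4,5-trimethoxyphenyl)boronic acid
Product: 20 (1R,2R,3R,5S,6S,7R)-2-hydroxy-1,3-dimethoxy-6-methyl-5-(prop-2-en-1-yl)-7-(3,4,5-trimethoxyphenyl)bicyclo[3.2.1]octan-8-one, via rhodium enolate 19 (not isolated)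
Conditions: [Rh(cod)OH]2 (5 mol%), 18 (2.5 equiv), 1,4-dioxane/H2O (10:1), 30 °C
Reagents that add atoms: none
Why: Aryl–rhodium(I), formed from 18 and Rh–OH, inserts the C=C of the 2-methoxy enone (Hayashi–Miyaura 1,4-addition) to give the oxa-π-allyl rhodium enolate 19, which adds to the tethered aldehyde before it is protonated, and hydrolysis of the rhodium aldolate returns Rh–OH. The closest known reaction type is the rhodium-catalysed tandem conjugate arylation–aldol cyclisation of enones that carry a tethered carbonyl group. The aldol closes the six-membered ring C1–C2–C3–C4–C5–C8 in the 6-(enolendo)-exo-trig mode and thereby bridges the cyclopentanone. C7 is set by aryl delivery anti to the adjacent C6 methyl; C1 follows because the arm, held on the opposite face by the quaternary C5, can reach the enolate carbon only from its own side; C2 is set by a closed chair-like transition state in which the aldehyde oxygen is bound to the rhodium on the enolate oxygen (hydroxyl axial, syn to C8=O) with the C3 methoxy equatorial. The step needs 1,4-arylation of the electron-rich enone to outrun 1,2-arylation of the aldehyde and aldol closure to outrun protonation of 19; the low temperature, the phosphine-free diene catalyst and the intramolecular six-ring closure should secure both.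

**Compound list**
1 | methyl (2S)-2,3-dihydroxypropanoate | COC(=O)[C@@H](O)CO | starting material
2 | methyl (2S)-3-{[tert-butyl(diphenyl)silyl]oxy}-2-hydroxypropanoate | COC(=O)[C@@H](O)CO[Si](c1ccccc1)(c1ccccc1)C(C)(C)C | intermediate
3 | methyl (2S)-3-{[tert-butyl(diphenyl)silyl]oxy}-2-methoxypropanoate | COC(=O)[C@@H](OC)CO[Si](c1ccccc1)(c1ccccc1)C(C)(C)C | intermediate
4 | (2R)-3-{[tert-butyl(diphenyl)silyl]oxy}-2-methoxypropan-1-ol | OC[C@@H](OC)CO[Si](c1ccccc1)(c1ccccc1)C(C)(C)C | intermediate
5 | (4R)-4-methyloxolan-2-one | C[C@H]1COC(=O)C1 | starting material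
6 | (2S)-3-{[tert-butyl(diphenyl)silyl]oxy}-2-methoxypropyl trifluoromethanesulfonate | O=S(=O)(OC[C@@H](OC)CO[Si](c1ccccc1)(c1ccccc1)C(C)(C)C)C(F)(F)F | intermediate (not isolated)
7 | lithium (4R)-4-methyl-4,5-dihydrofuran-2-olate | C[C@H]1COC(O[Li])=C1 | intermediate (not isolated)
8 | (3R,4R)-3-[(2R)-3-{[tert-butyl(diphenyl)silyl]oxy}-2-methoxypropyl]-4-methyloxolan-2-one | C[C@H]1COC(=O)[C@@H]1C[C@@H](OC)CO[Si](c1ccccc1)(c1ccccc1)C(C)(C)C | intermediate
9 | lithium (4R)-3-[(2R)-3-{[tert-butyl(diphenyl)silyl]oxy}-2-methoxypropyl]-4-methyl-4,5-dihydrofuran-2-olate | C[C@H]1COC(O[Li])=C1C[C@@H](OC)CO[Si](c1ccccc1)(c1ccccc1)C(C)(C)C | intermediate (not isolated)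
10 | (3S,4R)-3-[(2R)-3-{[tert-butyl(diphenyl)silyl]oxy}-2-methoxypropyl]-4-methyl-3-(prop-2-en-1-yl)oxolan-2-one | C=CC[C@]1(C[C@@H](OC)CO[Si](c2ccccc2)(c2ccccc2)C(C)(C)C)[C@@H](C)COC1=O | intermediate
11 | diethyl (methoxymethyl)phosphonate | COCP(=O)(OCC)OCC | starting material
12 | diethyl [lithio(methoxy)methyl]phosphonate | [Li]C(OC)P(=O)(OCC)OCC | intermediate (not isolated)
13 | diethyl [(3S)-3-[(2R)-3-{[tert-butyl(diphenyl)silyl]oxy}-2-methoxypropyl]-3-[(2R)-1-hydroxypropan-2-yl]-1-methoxy-2-oxohex-5-en-1-yl]phosphonate (C1 epimers) | C=CC[C@](C[C@@H](OC)CO[Si](c1ccccc1)(c1ccccc1)C(C)(C)C)([C@@H](C)CO)C(=O)C(OC)P(=O)(OCC)OCC | intermediate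
14 | diethyl [(3S)-3-[(2R)-3-{[tert-butyl(diphenyl)silyl]oxy}-2-methoxypropyl]-1-methoxy-2-oxo-3-[(2R)-1-oxopropan-2-yl]hex-5-en-1-yl]phosphonate (C1 epimers) | C=CC[C@](C[C@@H](OC)CO[Si](c1ccccc1)(c1ccccc1)C(C)(C)C)([C@@H](C)C=O)C(=O)C(OC)P(=O)(OCC)OCC | intermediate (not isolated)
15 | (4S,5S)-5-[(2R)-3-{[tert-butyl(diphenyl)silyl]oxy}-2-methoxypropyl]-2-methoxy-4-methyl-5-(prop-2-en-1-yl)cyclopent-2-en-1-one | C=CC[C@]1(C[C@@H](OC)CO[Si](c2ccccc2)(c2ccccc2)C(C)(C)C)[C@@H](C)C=C(OC)C1=O | intermediate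
16 | (4S,5S)-5-[(2R)-3-hydroxy-2-methoxypropyl]-2-methoxy-4-methyl-5-(prop-2-en-1-yl)cyclopent-2-en-1-one | C=CC[C@]1(C[C@@H](OC)CO)[C@@H](C)C=C(OC)C1=O | intermediate
17 | (2R)-2-methoxy-3-[(1S,5S)-3-methoxy-5-methyl-2-oxo-1-(prop-2-en-1-yl)cyclopent-3-en-1-yl]propanal | C=CC[C@]1(C[C@@H](OC)C=O)[C@@H](C)C=C(OC)C1=O | intermediate
18 | (3,4,5-trimethoxyphenyl)boronic acid | OB(O)c1cc(OC)c(OC)c(OC)c1 | starting material
19 | (cycloocta-1,5-diene)rhodium(I) enolate of (3R,4S,5S)-2-methoxy-5-[(2R)-2-methoxy-3-oxopropyl]-4-methyl-5-(prop-2-en-1-yl)-3-(3,4,5-trimethoxyphenyl)cyclopentan-1-one | C=CC[C@]1(C[C@@H](OC)C=O)[C@@H](C)[C@H](c2cc(OC)c(OC)c(OC)c2)C(OC)=C1O[Rh].C1=CCCC=CCC1 | intermediate (not isolated)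
20 | (1R,2R,3R,5S,6S,7R)-2-hydroxy-1,3-dimethoxy-6-methyl-5-(prop-2-en-1-yl)-7-(3,4,5-trimethoxyphenyl)bicyclo[3.2.1]octan-8-one | C=CC[C@@]12C[C@@H](OC)[C@@H](O)[C@@](OC)(C1=O)[C@@H](c1cc(OC)c(OC)c(OC)c1)[C@@H]2C | target

**Step count**
Total steps: 10. Longest linear sequence: 10 steps (1 → 2 → 3 → 4 → 8 → 10 → 13 → 15 → 16 → 17 → 20); 5, 11 and 18 enter as purchased fragments.

**Steps most likely to fail**

Step 10. Aryl transfer to the aldehyde may compete with insertion into the hindered, electron-rich enone, or the rhodium enolate may be protonated before it closes the ring. The fallback separates the two bond formations and keeps the aldehyde masked during arylation. It sets out from 15: (3,4,5-trimethoxyphenyl)magnesium bromide with CuBr·SMe2 and BF3·OEt2 in THF at −78 °C should add the aryl group anti to the ring methyl and give the aryl ketone F1 as both epimers at the methoxy-bearing α-carbon. TBAF/AcOH then gives the alcohol F2, and Dess–Martin periodinane gives the keto aldehyde F3. Soft enolisation of the α-methoxy ketone (MgBr2·OEt2, Et3N, CH2Cl2), which has only one enolisable α-carbon, followed by intramolecular aldol addition through the magnesium-chelated chair, closes the ring and comes back to the route at 20.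

Step 4. The β-alkoxy triflate may be lost by elimination or ionisation, or the lactone enolate may self-condense faster than it is alkylated at the β-branched carbon. The fallback attaches the arm by olefination instead of SN2 and sets out from 5 and 3. Lactone 5 with excess LDA and diethyl chlorophosphate (enol phosphate to phosphonate shift) gives the phosphono lactone F4. Ester 3 with DIBAL-H at −78 °C gives the aldehyde F5. Horner–Wadsworth–Emmons coupling of the two (LiCl, DBU, MeCN) gives the alkylidene lactone F6. Conjugate reduction with L-Selectride (THF, −78 °C) places hydride on the exocyclic carbon and generates lithium enolate 9, which is allylated as in step 5, so the fallback comes back to the route at 10.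

Step 6. The phosphonate anion may fail to add to the lactone carbonyl, which is shielded by the adjacent quaternary centre. The fallback forms the ring before the quaternary centre and sets out from 8. Anion 12 opens this less hindered lactone to the hydroxy ketophosphonate F7. Dess–Martin oxidation gives the aldehyde F8, and LiCl/iPr2NEt olefination gives the cyclopentenone F9. Kinetic α′-deprotonation (LiHMDS, THF, −78 °C) and allyl bromide, again anti to the ring methyl, then install the quaternary centre and come back to the route at 15.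

**Further compounds**
F1 | step 10 | (3R,4S,5S)-5-[(2R)-3-{[tert-butyl(diphenyl)silyl]oxy}-2-methoxypropyl]-2-methoxy-4-methyl-5-(prop-2-en-1-yl)-3-(3,4,5-trimethoxyphenyl)cyclopentan-1-one (C2 epimers) | C=CC[C@]1(C[C@@H](OC)CO[Si](c2ccccc2)(c2ccccc2)C(C)(C)C)[C@@H](C)[C@H](c2cc(OC)c(OC)c(OC)c2)C(OC)C1=O
F2 | step 10 | (3R,4S,5S)-5-[(2R)-3-hydroxy-2-methoxypropyl]-2-methoxy-4-methyl-5-(prop-2-en-1-yl)-3-(3,4,5-trimethoxyphenyl)cyclopentan-1-one (C2 epimers) | C=CC[C@]1(C[C@@H](OC)CO)[C@@H](C)[C@H](c2cc(OC)c(OC)c(OC)c2)C(OC)C1=O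
F3 | step 10 | (2R)-2-methoxy-3-[(1S,4R,5S)-3-methoxy-5-methyl-2-oxo-1-(prop-2-en-1-yl)-4-(3,4,5-trimethoxyphenyl)cyclopentyl]propanal (ring C3 epimers) | C=CC[C@]1(C[C@@H](OC)C=O)[C@@H](C)[C@H](c2cc(OC)c(OC)c(OC)c2)C(OC)C1=O
F4 | step 4 | diethyl [(4S)-4-methyl-2-oxooxolan-3-yl]phosphonate (C3 epimers) | C[C@H]1COC(=O)C1P(=O)(OCC)OCC
F5 | step 4 | (2S)-3-{[tert-butyl(diphenyl)silyl]oxy}-2-methoxypropanal | O=C[C@@H](OC)CO[Si](c1ccccc1)(c1ccccc1)C(C)(C)C
F6 | step 4 | (3E,4R)-3-[(2R)-3-{[tert-butyl(diphenyl)silyl]oxy}-2-methoxypropylidene]-4-methyloxolan-2-one | C[C@H]1COC(=O)/C1=C/[C@@H](OC)CO[Si](c1ccccc1)(c1ccccc1)C(C)(C)C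
F7 | step 6 | diethyl [(3R,4R)-3-[(2R)-3-{[tert-butyl(diphenyl)silyl]oxy}-2-methoxypropyl]-5-hydroxy-1-methoxy-4-methyl-2-oxopentyl]phosphonate (C1 epimers) | C[C@@H](CO)[C@@H](C[C@@H](OC)CO[Si](c1ccccc1)(c1ccccc1)C(C)(C)C)C(=O)C(OC)P(=O)(OCC)OCC
F8 | step 6 | diethyl [(3R,4R)-3-[(2R)-3-{[tert-butyl(diphenyl)silyl]oxy}-2-methoxypropyl]-1-methoxy-4-methyl-2,5-dioxopentyl]phosphonate (C1 epimers) | C[C@@H](C=O)[C@@H](C[C@@H](OC)CO[Si](c1ccccc1)(c1ccccc1)C(C)(C)C)C(=O)C(OC)P(=O)(OCC)OCC
F9 | step 6 | (4S,5R)-5-[(2R)-3-{[tert-butyl(diphenyl)silyl]oxy}-2-methoxypropyl]-2-methoxy-4-methylcyclopent-2-en-1-one | C[C@H]1C=C(OC)C(=O)[C@@H]1C[C@@H](OC)CO[Si](c1ccccc1)(c1ccccc1)C(C)(C)C
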